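**Plan**
- Cuts, last to first: the ten O–CH3 bonds; the O–benzyl bond on ring E; the diaryl ether bonds C4–O–D1 and A–O–B1 (Ullmann couplings at an aryl iodide); then, two bonds at once, B6–O(C1) together with B1–I.
- Enabling feature: ring B has neighbouring ether oxygens on B1 (to ring A) and B6 (to ring C), an oxygen on B2 and a hydrogen on B5. This is the pattern left when a nucleophile and an electrophile add across the B1≡B6 bond of 3,5-dimethoxybenzyne, the nucleophile going to the carbon remote from the flanking methoxy group.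
- Rings D and E repeat rings B and C atom for atom (D1, D2, D5, D6 match B1, B2, B5, B6; ring E differs from ring C only in what O4 finally carries), so one iodide serves as both the BC and the DE unit.
- Forward order (no ring is built, five preformed benzene rings are joined): C + B gives the iodide; one portion takes on ring A and loses its benzyl group; this ABC phenol is joined to a second portion of the iodide; debenzylation; demethylation.
- Stereochemistry: the target has no stereocentre, so none has to be set.

Key step: step 6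

Remark: the rings are lettered A to E from the 3,5-dihydroxyphenoxy end (A) to the 2,4,6-trihydroxyphenoxy end (E). B1 and D1 are the carbons bonded to the oxygen leading to rings A and C, B6 and D6 those bonded to the oxygen leading to rings C and E, C1 carries the B–C oxygen and C4 the C–D oxygen. All hydroxyls are carried as methyl ethers except O4 of ring C and O4 of ring E, which are benzyl ethers, so that rings D and E carry exactly the protecting groups of rings B and C.

**Route**

Step 1
Reactants: 1 3,5-dimethoxyphenol
Product: 2 3,5-dimethoxyphenyl isopropylcarbamate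
Conditions: i-PrNCO, Et3N (cat.), CH2Cl2, rt
Reagents that add atoms: isopropyl isocyanate, CC(C)N=C=O
Why: Amine-catalysed addition of a phenol to an isocyanate (carbamoylation) installs the N-isopropyl carbamate, which directs metalation and is later removed under mild base.

Step 2
Reactants: 2 3,5-dimethoxyphenyl isopropylcarbamate
Product: 6 3,5-dimethoxy-2-(trimethylsilyl)phenyl isopropylcarbamate, via N-silyl carbamate 3 (not isolated), via aryllithium 4 (not isolated), via bis-silyl carbamate 5 (not isolated)
Conditions: TBSOTf, TMEDA, Et2O, 0 °C → rt; then n-BuLi, TMEDA, −78 °C; TMSCl, −78 °C → rt; aq. NaHSO4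
Reagents that add atoms: chlorotrimethylsilane, C[Si](C)(C)Cl
Why: Directed ortho-metalation: after N-silylation in the flask, the carbamate and its neighbouring methoxy group together direct n-BuLi/TMEDA to the carbon between them (C2 and C6 are equivalent), the carbamate being a stronger director than the two methoxy groups flanking C4, and TMSCl silylates the aryllithium before the N–Si bond is hydrolysed on work-up.

Step 3
Reactants: 6 3,5-dimethoxy-2-(trimethylsilyl)phenyl isopropylcarbamate
Product: 8 3,5-dimethoxy-2-(trimethylsilyl)phenyl trifluoromethanesulfonate, via silylphenol 7 (not isolated)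
Conditions: DBU, Et2NH, MeCN, 40 °C; then PhNTf2, rt
Reagents that add atoms: N-phenylbis(trifluoromethanesulfonimide), O=S(=O)(N(c1ccccc1)S(=O)(=O)C(F)(F)F)C(F)(F)F
Why: Base-induced carbamate cleavage (loss of isopropyl isocyanate, scavenged by diethylamine as a urea) frees the phenoxide, which is O-triflated in the same flask, the standard entry to ortho-silylaryl triflates.

Step 4
Reactants: 9 2,6-dimethoxy-1,4-benzoquinone
Product: 10 2,6-dimethoxybenzene-1,4-diol
Conditions: Na2S2O4, EtOAc/H2O, rt, argon
Reagents that add atoms: none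
Why: Dithionite reduction of a quinone to its hydroquinone is fast and clean, and the crude diol is carried on under argon to avoid re-oxidation.

Step 5
Reactants: 10 2,6-dimethoxybenzene-1,4-diol; 11 benzyl bromide
Product: 12 4-(benzyloxy)-2,6-dimethoxyphenol
Conditions: K2CO3 (1.1 equiv), 11 (1.0 equiv), DMF (degassed), rt
Reagents that add atoms: none
Why: Williamson etherification should go to O4, which is unhindered and, with two meta methoxy groups, the more acidic hydroxyl, whereas O1 is flanked by two methoxy groups.

Step 6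
Reactants: 12 4-(benzyloxy)-2,6-dimethoxyphenol; 8 3,5-dimethoxy-2-(trimethylsilyl)phenyl trifluoromethanesulfonate
Product: 16 5-(benzyloxy)-2-(2-iodo-3,5-dimethoxyphenoxy)-1,3-dimethoxybenzene (BC iodide), via potassium phenoxide 13 (not isolated), via 3,5-dimethoxybenzyne 14 (not isolated), via aryl potassium 15 (not isolated)
Conditions: KH (1.0 equiv), THF, 0 °C → rt; then KF, 18-crown-6, n-C4F9I (3 equiv), 8 (1.5 equiv, added slowly), THF, rt → 40 °C, dark, argon sweep
Reagents that add atoms: nonafluoro-1-iodobutane, FC(F)(F)C(F)(F)C(F)(F)C(F)(F)I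
Why: Proposed new method: fluoride attacks silicon of 8 and triflate leaves to give aryne 14; phenoxide 13 adds to the aryne carbon B6, remote from the B2 methoxy group, and the resulting B1 anion 15, flanked by two oxygens, takes iodine from n-C4F9I by halogen-bond-assisted iodine transfer, after which the perfluorobutyl anion collapses to octafluorobutene and fluoride. The closest known reaction types are the fluoride-induced O-arylation of phenols by ortho-silylaryl triflates, in which the same anion is simply protonated, and three-component aryne couplings in which a sulfur or nitrogen nucleophile adds and the aryl anion is quenched by a halogen donor. No ring is closed and no stereocentre is formed. The step needs regioselectivity (oxygen to B6, iodine to B1), and the B2 methoxy group secures it by distorting the aryne so that B6 is the more electrophilic and less crowded terminus and the developing charge sits on B1 next to the withdrawing oxygen. Iodination must outrun protonation, which is secured by complete deprotonation of 12 with KH (H2 as the only by-product), a medium without acidic hydrogens and an excess of the iodine donor, while slow addition of 8 keeps anion 15 away from unreacted triflate and from a second aryne. C-Arylation of the phenoxide is excluded because both ortho positions and the para position of ring C are substituted.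

Step 7
Reactants: 16 5-(benzyloxy)-2-(2-iodo-3,5-dimethoxyphenoxy)-1,3-dimethoxybenzene; 1 3,5-dimethoxyphenol
Product: 17 5-(benzyloxy)-2-[2-(3,5-dimethoxyphenoxy)-3,5-dimethoxyphenoxy]-1,3-dimethoxybenzene (ABC benzyl ether)
Conditions: CuI (cat.), picolinic acid (cat.), K3PO4, 1 (1.5 equiv), DMSO, 90 °C
Reagents that add atoms: none
Why: Ullmann diaryl ether synthesis with a ligand that tolerates ortho-substituted, electron-rich aryl iodides; the phenol partner is unhindered and the oxygens beside the iodine can assist copper insertion.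

Step 8
Reactants: 17 ABC benzyl ether
Product: 18 4-[2-(3,5-dimethoxyphenoxy)-3,5-dimethoxyphenoxy]-3,5-dimethoxyphenol (ABC phenol)
Conditions: H2 (1 atm), Pd/C, EtOAc/MeOH, rt
Reagents that add atoms: none
Why: Hydrogenolysis of the benzyl ether frees O4 of ring C; methyl and diaryl ethers are inert and the iodide has already been consumed.

Step 9
Reactants: 18 ABC phenol; 16 5-(benzyloxy)-2-(2-iodo-3,5-dimethoxyphenoxy)-1,3-dimethoxybenzene
Product: 19 5-(benzyloxy)-2-(2-{4-[2-(3,5-dimethoxyphenoxy)-3,5-dimethoxyphenoxy]-3,5-dimethoxyphenoxy}-3,5-dimethoxyphenoxy)-1,3-dimethoxybenzene (pentamer benzyl ether)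
Conditions: CuI (cat.), picolinic acid (cat.), K3PO4, 16 (1.3 equiv), DMSO, 100 °C
Reagents that add atoms: none
Why: Ullmann diaryl ether synthesis of the same kind as step 7, joining the unhindered 3,5-dioxygenated phenol 18 (O4 of ring C) to a second portion of iodide 16, whose two rings now become rings D and E and whose benzyl ether is untouched by the copper conditions.

Step 10
Reactants: 19 pentamer benzyl ether
Product: 20 4-(2-{4-[2-(3,5-dimethoxyphenoxy)-3,5-dimethoxyphenoxy]-3,5-dimethoxyphenoxy}-3,5-dimethoxyphenoxy)-3,5-dimethoxyphenol (deca-O-methyl pentamer)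
Conditions: H2 (1 atm), Pd/C, EtOAc/MeOH, rt
Reagents that add atoms: none
Why: Hydrogenolysis removes the single benzyl ether on ring E before the Lewis-acid step, so that no benzylating species is generated later beside electron-rich phloroglucinol rings.

Step 11
Reactants: 20 deca-O-methyl pentamer
Product: 21 2-[2-(3,5-dihydroxyphenoxy)-3,5-dihydroxyphenoxy]-5-[2,4-dihydroxy-6-(2,4,6-trihydroxyphenoxy)phenoxy]benzene-1,3-diol (CNP0018313.0)
Conditions: BBr3 (large excess), CH2Cl2, −78 °C → rt; then H2O, 0 °C; argon
Reagents that add atoms: none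
Why: Lewis-acid ether cleavage, in which BBr3 binds each methoxy oxygen and bromide removes the methyl group by SN2, should free the ten remaining phenols while leaving the aryl–O–aryl bonds intact.

**Compound list**
1 | 3,5-dimethoxyphenol | COc1cc(O)cc(OC)c1 | starting material
2 | 3,5-dimethoxyphenyl isopropylcarbamate | COc1cc(OC)cc(OC(=O)NC(C)C)c1 | intermediate
3 | N-silyl carbamate: 3,5-dimethoxyphenyl N-(tert-butyldimethylsilyl)-N-isopropylcarbamate | COc1cc(OC)cc(OC(=O)N(C(C)C)[Si](C)(C)C(C)(C)C)c1 | intermediate
4 | aryllithium: 2-lithio derivative of 3 | COc1cc(OC)c([Li])c(OC(=O)N(C(C)C)[Si](C)(C)C(C)(C)C)c1 | intermediate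
5 | bis-silyl carbamate: 3,5-dimethoxy-2-(trimethylsilyl)phenyl N-(tert-butyldimethylsilyl)-N-isopropylcarbamate | COc1cc(OC)c([Si](C)(C)C)c(OC(=O)N(C(C)C)[Si](C)(C)C(C)(C)C)c1 | intermediate
6 | 3,5-dimethoxy-2-(trimethylsilyl)phenyl isopropylcarbamate | COc1cc(OC)c([Si](C)(C)C)c(OC(=O)NC(C)C)c1 | intermediate
7 | silylphenol: 3,5-dimethoxy-2-(trimethylsilyl)phenol | COc1cc(OC)c([Si](C)(C)C)c(O)c1 | intermediate
8 | 3,5-dimethoxy-2-(trimethylsilyl)phenyl trifluoromethanesulfonate | COc1cc(OC)c([Si](C)(C)C)c(OS(=O)(=O)C(F)(F)F)c1 | intermediate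
9 | 2,6-dimethoxy-1,4-benzoquinone | COC1=CC(=O)C=C(OC)C1=O | starting material
10 | 2,6-dimethoxybenzene-1,4-diol | COc1cc(O)cc(OC)c1O | intermediate
11 | benzyl bromide | BrCc1ccccc1 | starting material
12 | 4-(benzyloxy)-2,6-dimethoxyphenol | COc1cc(OCc2ccccc2)cc(OC)c1O | intermediate
13 | potassium phenoxide: potassium 4-(benzyloxy)-2,6-dimethoxyphenolate | [K+].[O-]c1c(OC)cc(OCc2ccccc2)cc1OC | intermediate
14 | 3,5-dimethoxybenzyne (1,2-didehydro-3,5-dimethoxybenzene) | COC1=CC#CC(OC)=C1 | intermediate
15 | aryl potassium: potassium 2-[4-(benzyloxy)-2,6-dimethoxyphenoxy]-4,6-dimethoxybenzenide | [K+].COc1cc(OC)[c-]c(Oc2c(OC)cc(OCc3ccccc3)cc2OC)c1 | intermediate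
16 | 5-(benzyloxy)-2-(2-iodo-3,5-dimethoxyphenoxy)-1,3-dimethoxybenzene (BC iodide, also used as the DE unit) | COc1cc(OC)c(I)c(Oc2c(OC)cc(OCc3ccccc3)cc2OC)c1 | intermediate
17 | 5-(benzyloxy)-2-[2-(3,5-dimethoxyphenoxy)-3,5-dimethoxyphenoxy]-1,3-dimethoxybenzene (ABC benzyl ether) | COc1cc(OC)cc(Oc2c(OC)cc(OC)cc2Oc2c(OC)cc(OCc3ccccc3)cc2OC)c1 | intermediate
18 | 4-[2-(3,5-dimethoxyphenoxy)-3,5-dimethoxyphenoxy]-3,5-dimethoxyphenol (ABC phenol) | COc1cc(OC)cc(Oc2c(OC)cc(OC)cc2Oc2c(OC)cc(O)cc2OC)c1 | intermediate
19 | 5-(benzyloxy)-2-(2-{4-[2-(3,5-dimethoxyphenoxy)-3,5-dimethoxyphenoxy]-3,5-dimethoxyphenoxy}-3,5-dimethoxyphenoxy)-1,3-dimethoxybenzene (pentamer benzyl ether) | COc1cc(OC)cc(Oc2c(OC)cc(OC)cc2Oc2c(OC)cc(Oc3c(OC)cc(OC)cc3Oc3c(OC)cc(OCc4ccccc4)cc3OC)cc2OC)c1 | intermediate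
20 | 4-(2-{4-[2-(3,5-dimethoxyphenoxy)-3,5-dimethoxyphenoxy]-3,5-dimethoxyphenoxy}-3,5-dimethoxyphenoxy)-3,5-dimethoxyphenol (deca-O-methyl pentamer) | COc1cc(OC)cc(Oc2c(OC)cc(OC)cc2Oc2c(OC)cc(Oc3c(OC)cc(OC)cc3Oc3c(OC)cc(O)cc3OC)cc2OC)c1 | intermediate
21 | 2-[2-(3,5-dihydroxyphenoxy)-3,5-dihydroxyphenoxy]-5-[2,4-dihydroxy-6-(2,4,6-trihydroxyphenoxy)phenoxy]benzene-1,3-diol (CNP0018313.0) | Oc1cc(O)cc(Oc2c(O)cc(O)cc2Oc2c(O)cc(Oc3c(O)cc(O)cc3Oc3c(O)cc(O)cc3O)cc2O)c1 | target

**Summary**
Total step count: 11. Longest linear sequence: 9 steps (steps 1, 2, 3, 6, 7, 8, 9, 10, 11).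

**Steps most likely to fail**

1. Step 6. The aryl anion 15 may be protonated instead of taking iodine, the phenoxide 13 may be consumed by the fluoroalkene released from the iodine donor, or the anion may attack the sulfonyl group of unreacted 8. A first remedy inside the step is an iodine donor whose spent anion is inert, such as (iodoethynyl)benzene. The fallback gives up the aryne and builds the same ether by nucleophilic aromatic substitution; it sets out from 12 and returns to the route at 16. Commercial 1-fluoro-3,5-dimethoxybenzene would be nitrated (HNO3, Ac2O, 0 °C) at the carbon between fluorine and methoxy, the isomer nitrated between the two methoxy groups being removed by chromatography, to give 1-fluoro-3,5-dimethoxy-2-nitrobenzene F1. Phenol 12 would displace the fluoride ortho to the nitro group (K2CO3, DMF, 80 °C) to give 5-(benzyloxy)-2-(3,5-dimethoxy-2-nitrophenoxy)-1,3-dimethoxybenzene F2. Reduction with Fe and NH4Cl in EtOH/H2O, which spares the benzyl ether, would give 2-[4-(benzyloxy)-2,6-dimethoxyphenoxy]-4,6-dimethoxyaniline F3. Diazotisation (NaNO2, aq. HCl/MeCN, 0 °C) would give 2-[4-(benzyloxy)-2,6-dimethoxyphenoxy]-4,6-dimethoxybenzenediazonium chloride F4, and KI would convert it in a Sandmeyer-type iodination into 16. Ring closure of the diazonium salt onto ring C is not open, since both positions ortho to the ether oxygen carry methoxy groups.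

2. Step 7. Copper insertion into iodide 16, which has a substituent on each side of the iodine, may be slow, so that hydrodeiodination and oxidative loss of the phenol take over. The fallback reverses the polarity of the two partners; it sets out from 16 and returns at 17. Iodide 16 would be hydroxylated (Pd2(dba)3, t-BuXPhos, KOH, dioxane/H2O, 100 °C) to 2-[4-(benzyloxy)-2,6-dimethoxyphenoxy]-4,6-dimethoxyphenol F5. Chan–Lam coupling of this phenol with commercial 3,5-dimethoxyphenylboronic acid (Cu(OAc)2, pyridine, 4 Å molecular sieves, CH2Cl2, air, rt) would then give 17.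

3. Step 9. The same slow copper insertion into 16 may intervene at this later and more valuable stage, and phenol 18 may be lost by oxidation under prolonged heating. The fallback reverses the roles of the two partners and changes the metal; it sets out from 18 and 16 and returns at 19. Phenol 18 would be triflated (Tf2O, pyridine, CH2Cl2, 0 °C) to 4-[2-(3,5-dimethoxyphenoxy)-3,5-dimethoxyphenoxy]-3,5-dimethoxyphenyl trifluoromethanesulfonate F6. Iodide 16 would be hydroxylated as described under step 7 to 2-[4-(benzyloxy)-2,6-dimethoxyphenoxy]-4,6-dimethoxyphenol F5. Pd-catalysed C–O coupling of the unhindered triflate F6 with the hindered phenol F5 (Pd(OAc)2, t-BuXPhos, K3PO4, toluene, 100 °C) would then give 19.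

**Further compounds**
F1 | step 6 | 1-fluoro-3,5-dimethoxy-2-nitrobenzene | COc1cc(F)c([N+](=O)[O-])c(OC)c1
F2 | step 6 | 5-(benzyloxy)-2-(3,5-dimethoxy-2-nitrophenoxy)-1,3-dimethoxybenzene | COc1cc(OC)c([N+](=O)[O-])c(Oc2c(OC)cc(OCc3ccccc3)cc2OC)c1
F3 | step 6 | 2-[4-(benzyloxy)-2,6-dimethoxyphenoxy]-4,6-dimethoxyaniline | COc1cc(OC)c(N)c(Oc2c(OC)cc(OCc3ccccc3)cc2OC)c1
F4 | step 6 | 2-[4-(benzyloxy)-2,6-dimethoxyphenoxy]-4,6-dimethoxybenzenediazonium chloride | COc1cc(OC)c([N+]#N)c(Oc2c(OC)cc(OCc3ccccc3)cc2OC)c1.[Cl-]
F5 | step 7 | 2-[4-(benzyloxy)-2,6-dimethoxyphenoxy]-4,6-dimethoxyphenol | COc1cc(OC)c(O)c(Oc2c(OC)cc(OCc3ccccc3)cc2OC)c1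
F6 | step 9 | 4-[2-(3,5-dimethoxyphenoxy)-3,5-dimethoxyphenoxy]-3,5-dimethoxyphenyl trifluoromethanesulfonate | COc1cc(OC)cc(Oc2c(OC)cc(OC)cc2Oc2c(OC)cc(OS(=O)(=O)C(F)(F)F)cc2OC)c1
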